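**Retrosynthetic overview**

1. Feature: on the eleven-membered carbocycle, O7 is homoallylic to the C4=C5 alkene and γ to the carboxyl carbon C14 on C5, so the acid and the C7 oxygen are a latent five-membered lactone (O7–C14–C5–C6–C7) bridging the ring.
2. Target ⇒ silyl-protected bicyclic alkylidene butyrolactone (lactone opening, allyl ester, O7 isovalerylation, deallylation, desilylation) ⇒ cycloundec-4-yn-7-ol + CO by transannular palladium cyclocarbonylation (forms C14–O7 and C14–C5, fixes the C4=C5 geometry).
3. Cycloundecyne ⇒ methyl-capped diyne by ring-closing alkyne metathesis at C4≡C5; the carbocycle is formed first, the lactone second.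
4. Diyne ⇒ (7S)-epoxide + 1-propynyllithium (C5–C6), after alkenyllithium + Weinreb amide (C1–C11) and CBS reduction (C11).
5. Epoxy Weinreb amide ⇐ 3,3-dimethylglutaric anhydride (C7–C11; kinetic resolution sets C7); alkenyl bromide ⇐ 3-bromobut-3-en-1-ol + 1-propynyllithium.

Key step: step 16

Assumptions:
- Ring atoms are numbered C1 (bearing methylene C15) to C11 (free carbinol) in the order of the target SMILES; C5 bears carboxyl C14, C7 the isovalerate and C9 the two methyls. Locants in the names of the cyclic compounds follow this numbering. The target is (7S,11S) with an E (ring-cis) C4=C5 bond.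
- 1-Propynyllithium is used as the commercial, weighable form of propyne.
- The (S,S)-cobalt salen catalyst is taken to leave the (S)-epoxide unreacted, as it does for simple alkyl oxiranes.
- TBS = tert-butyldimethylsilyl, TES = triethylsilyl.

**Route**

Step 1
Reactants: 1 3,3-dimethylglutaric anhydride
Product: 3 4,4-dimethyloxan-2-one, via sodium 5-hydroxy-3,3-dimethylpentanoate 2 (not isolated)
Conditions: NaBH4, THF, 0 °C → rt; then 6 M HCl
Reagents that add atoms: none
Why: Borohydride reduction of one carbonyl of the symmetric cyclic anhydride (anhydride-to-lactone reduction) should give the hydroxy carboxylate, which lactonises on acidification; symmetry removes any regiochemical question.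

Step 2
Reactants: 3 4,4-dimethyloxan-2-one
Product: 4 5-hydroxy-N-methoxy-N,3,3-trimethylpentanamide
Conditions: MeNHOMe·HCl, AlMe3, CH2Cl2, 0 °C → rt; aqueous potassium sodium tartrate
Reagents that add atoms: N,O-dimethylhydroxylamine hydrochloride, CNOC.Cl
Why: Weinreb aminolysis of the lactone by the aluminium amide formed in the flask should open the ring to the hydroxy amide, which is taken on at once so that it cannot relactonise.

Step 3
Reactants: 4 5-hydroxy-N-methoxy-N,3,3-trimethylpentanamide
Product: 5 N-methoxy-N,3,3-trimethyl-5-oxopentanamide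
Conditions: Dess–Martin periodinane, NaHCO3, CH2Cl2, 0 °C → rt
Reagents that add atoms: none
Why: Buffered Dess–Martin oxidation should convert the primary alcohol into the aldehyde without touching the Weinreb amide.

Step 4
Reactants: 5 N-methoxy-N,3,3-trimethyl-5-oxopentanamide
Product: 6 N-methoxy-N,3,3-trimethylhex-5-enamide
Conditions: Ph3PCH3Br, KN(SiMe3)2, THF, −78 → 0 °C
Reagents that add atoms: methyltriphenylphosphonium bromide, C[P+](c1ccccc1)(c1ccccc1)c1ccccc1.[Br-]
Why: Wittig methylenation; the non-stabilised ylide should react with the aldehyde far faster than with the Weinreb amide at low temperature and supplies C6.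

Step 5
Reactants: 6 N-methoxy-N,3,3-trimethylhex-5-enamide
Product: 7 racemic N-methoxy-N,3,3-trimethyl-4-(oxiran-2-yl)butanamide
Conditions: mCPBA, NaHCO3, CH2Cl2, 0 °C → rt
Reagents that add atoms: mCPBA (3-chloroperoxybenzoic acid), OOC(=O)c1cccc(Cl)c1
Why: Prilezhaev epoxidation of the only alkene should give the terminal epoxide.

Step 6
Reactants: 7 racemic N-methoxy-N,3,3-trimethyl-4-(oxiran-2-yl)butanamide
Product: 8 N-methoxy-N,3,3-trimethyl-4-[(2S)-oxiran-2-yl]butanamide
Conditions: (S,S)-Co(salen)(OAc) (0.5 mol%; salen = N,N'-bis(3,5-di-tert-butylsalicylidene)cyclohexane-1,2-diaminate), H2O (0.55 equiv), THF, 0 °C → rt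
Reagents that add atoms: none
Why: Jacobsen hydrolytic kinetic resolution: the chiral cobalt salen complex should hydrolyse the (R)-epoxide much faster, so the (S)-epoxide is recovered and C7 is set by the catalyst.

Step 7
Reactants: 9 3-bromobut-3-en-1-ol
Product: 10 3-bromobut-3-en-1-yl trifluoromethanesulfonate
Conditions: Tf2O, pyridine, CH2Cl2, −78 → −20 °C
Reagents that add atoms: trifluoromethanesulfonic anhydride, O=S(=O)(OS(=O)(=O)C(F)(F)F)C(F)(F)F
Why: Sulfonylation of the primary alcohol should give the triflate, which is used cold and without storage.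

Step 8
Reactants: 10 3-bromobut-3-en-1-yl trifluoromethanesulfonate; 11 1-propynyllithium
Product: 12 2-bromohept-1-en-5-yne
Conditions: THF/DMPU, −78 → −20 °C
Reagents that add atoms: none
Why: SN2 alkylation of the alkynyllithium by the primary triflate should be fast enough at low temperature to outrun elimination, and the vinyl bromide is inert.

Step 9
Reactants: 12 2-bromohept-1-en-5-yne; 8 N-methoxy-N,3,3-trimethyl-4-[(2S)-oxiran-2-yl]butanamide
Product: 14 2,2-dimethyl-5-methylidene-1-[(2S)-oxiran-2-yl]dec-8-yn-4-one, via hept-1-en-5-yn-2-yllithium 13 (not isolated)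
Conditions: t-BuLi (2 equiv per 12), Et2O, −78 °C; then 8, THF, −78 °C; NH4Cl (aq)
Reagents that add atoms: none
Why: Bromine–lithium exchange followed by Weinreb ketone synthesis should form the C1–C11 bond and stop at the enone because the chelated tetrahedral adduct survives until work-up; without a Lewis acid the epoxide is not opened at −78 °C.

Step 10
Reactants: 14 2,2-dimethyl-5-methylidene-1-[(2S)-oxiran-2-yl]dec-8-yn-4-one
Product: 15 (4S)-2,2-dimethyl-5-methylidene-1-[(2S)-oxiran-2-yl]dec-8-yn-4-ol
Conditions: (R)-Me-CBS oxazaborolidine (0.3 equiv), catecholborane, toluene, −78 °C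
Reagents that add atoms: none
Why: Corey–Bakshi–Shibata reduction with the alkenyl group as the large substituent should deliver hydride under catalyst control to give the (S)-carbinol at C11 (the (S)-catalyst gives R with this priority pattern, so the (R)-catalyst is used); epoxide and alkyne are inert to catecholborane at this temperature.

Step 11
Reactants: 15 (4S)-2,2-dimethyl-5-methylidene-1-[(2S)-oxiran-2-yl]dec-8-yn-4-ol
Product: 16 tert-butyl-[(4S)-2,2-dimethyl-5-methylidene-1-[(2S)-oxiran-2-yl]dec-8-yn-4-yl]oxy-dimethylsilane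
Conditions: TBSCl, imidazole, DMAP (cat.), DMF, rt
Reagents that add atoms: TBSCl (tert-butyldimethylsilyl chloride), CC(C)(C)[Si](C)(C)Cl
Why: Imidazole-mediated silylation should protect O11 under conditions that are not Lewis acidic enough to open the epoxide.

Step 12
Reactants: 16 the TBS ether from step 11; 11 1-propynyllithium
Product: 17 (5S,9S)-9-(tert-butyldimethylsilyloxy)-7,7-dimethyl-10-methylidenepentadeca-2,13-diyn-5-ol
Conditions: BF3·OEt2, THF, −78 °C; NH4Cl (aq)
Reagents that add atoms: none
Why: BF3-promoted alkynylation of the terminal epoxide (Yamaguchi conditions) should attack the unsubstituted carbon C6 and form the C5–C6 bond; the C7–O bond is not broken, so the S configuration is carried over.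

Step 13
Reactants: 17 the diynol from step 12
Product: 18 TES ether of 17 at O7
Conditions: TESCl, imidazole, CH2Cl2, 0 °C → rt
Reagents that add atoms: TESCl (chlorotriethylsilane), CC[Si](Cl)(CC)CC
Why: Silylation masks the free hydroxyl so that it cannot exchange with the silanolate ligands of the molybdenum alkylidyne in the next step.

Step 14
Reactants: 18 the bis-silyl diyne from step 13
Product: 19 (7S,11S)-11-(tert-butyldimethylsilyloxy)-9,9-dimethyl-1-methylidene-7-(triethylsilyloxy)cycloundec-4-yne
Conditions: Mo(≡CC6H4-4-OMe)(OSiPh3)3 (15 mol%), 5 Å molecular sieves, toluene (0.5 mM), 80 °C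
Reagents that add atoms: none
Why: Ring-closing alkyne metathesis: the molybdenum alkylidyne should exchange the two methyl-capped alkynes through metallacyclobutadienes while the sieves trap but-2-yne, so that at high dilution the C4≡C5 bond of the eleven-membered ring forms; the alkene and silyl ethers are inert, and the gem-dimethyl group at C9 and the sp2 carbon C1 ease closure of a ring only slightly more strained than the twelve-membered cycloalkynes this reaction routinely gives.

Step 15
Reactants: 19 the bis-silyl cycloundecyne from step 14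
Product: 20 (7S,11S)-11-(tert-butyldimethylsilyloxy)-9,9-dimethyl-1-methylidenecycloundec-4-yn-7-ol
Conditions: pyridinium p-toluenesulfonate, MeOH/CH2Cl2, 0 °C
Reagents that add atoms: none
Why: Mild acidic methanolysis should cleave the secondary TES ether selectively while the bulkier TBS ether at O11 stays.

Step 16
Reactants: 20 (7S,11S)-11-(tert-butyldimethylsilyloxy)-9,9-dimethyl-1-methylidenecycloundec-4-yn-7-ol
Product: 21 (4E,7S,11S)-11-(tert-butyldimethylsilyloxy)-9,9-dimethyl-1-methylidenecycloundec-4-ene-5,7-carbolactone (α-alkylidene-γ-butyrolactone O7–C14(=O)–C5)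
Conditions: PdCl2 (10 mol%), PPh3 (20 mol%), SnCl2 (10 mol%), CO (7 atm), MeCN, 75 °C
Reagents that add atoms: carbon monoxide, [C-]#[O+]
Why: Under CO the C7 hydroxyl converts chloride-ligated divalent palladium into an alkoxycarbonyl complex (Pd–C14(=O)–O7, with loss of HCl), the C4≡C5 triple bond then inserts syn into the Pd–C14 bond with C14 going to C5 and palladium to C4, and HCl cleaves the vinyl–palladium bond with retention so that H on C4 ends cis to C14 and the catalyst is returned. The closest known reaction is the PdCl2/PPh3/SnCl2 cyclocarbonylation of but-3-yn-1-ols, internal alkynes included, to α-alkylidene-γ-butyrolactones, here run across a ring. The five-membered lactone O7–C14–C5–C6–C7 closes in 5-exo-dig mode, forming the C14–O7 and C14–C5 bonds and bridging C5 and C7 of the carbocycle. No stereocentre is created and C7 and C11 are not touched; the C4=C5 geometry follows from the syn insertion, which on a ring alkyne can only give the ring-cis alkene (C3 cis to C6, trans to the carbonyl, E by the sequence rule). The step needs C14 on C5 and not on C4 and reaction at O7 and not O11: the O7 tether makes five-membered closure onto C5 far easier than six-membered closure onto C4, O11 is blocked as its silyl ether, and the bent ring alkyne should insert faster than an unstrained internal alkyne. Being an addition, the step leaves no by-product, and the lactone at once tells O7 apart from O11 for the later acylation.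

Step 17
Reactants: 21 the bicyclic lactone from step 16
Product: 23 allyl (4E,7S,11S)-11-(tert-butyldimethylsilyloxy)-7-hydroxy-9,9-dimethyl-1-methylidenecycloundec-4-ene-5-carboxylate, via potassium hydroxy carboxylate 22 (not isolated)
Conditions: KOH (1.05 equiv), THF/H2O, rt; evaporate to dryness; allyl bromide, DMF, 0 °C → rt
Reagents that add atoms: potassium hydroxide, [K+].[OH-]; allyl bromide, C=CCBr
Why: Saponification followed by SN2 O-alkylation of the dry potassium carboxylate should give the allyl ester without ever forming the free γ-hydroxy acid, which would relactonise.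

Step 18
Reactants: 23 the hydroxy allyl ester from step 17; 24 isovaleric anhydride
Product: 25 allyl (4E,7S,11S)-11-(tert-butyldimethylsilyloxy)-9,9-dimethyl-1-methylidene-7-(3-methylbutanoyloxy)cycloundec-4-ene-5-carboxylate
Conditions: DMAP (cat.), Et3N, CH2Cl2, 0 °C
Reagents that add atoms: none
Why: DMAP-catalysed acyl transfer from the anhydride to the secondary C7 hydroxyl should be faster than relactonisation onto the conjugated allyl ester, and O11 is still silylated.

Step 19
Reactants: 25 the allyl ester isovalerate from step 18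
Product: 26 (4E,7S,11S)-11-(tert-butyldimethylsilyloxy)-9,9-dimethyl-1-methylidene-7-(3-methylbutanoyloxy)cycloundec-4-ene-5-carboxylic acid
Conditions: Pd(PPh3)4 (5 mol%), morpholine, THF, rt; then dilute HCl wash
Reagents that add atoms: none
Why: Tsuji–Trost deallylation: zerovalent palladium should ionise only the allyl ester to a π-allyl complex that morpholine intercepts, leaving the isovalerate and the silyl ether untouched.

Step 20
Reactants: 26 the silyl-protected acid from step 19
Product: 27 (4E,7S,11S)-11-hydroxy-9,9-dimethyl-1-methylidene-7-(3-methylbutanoyloxy)cycloundec-4-ene-5-carboxylic acid (CNP0400752.1)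
Conditions: HF·pyridine, pyridine, THF, 0 °C → rt
Reagents that add atoms: none
Why: Buffered fluoride desilylation should free the C11 hydroxyl without acyl migration, ester cleavage or ionisation of the allylic alcohol.

**Compound list**

1 | 3,3-dimethylglutaric anhydride | CC1(C)CC(=O)OC(=O)C1 | starting material
2 | sodium 5-hydroxy-3,3-dimethylpentanoate | [Na+].[O-]C(=O)CC(C)(C)CCO | intermediate (not isolated)
3 | 4,4-dimethyloxan-2-one | CC1(C)CCOC(=O)C1 | intermediate
4 | 5-hydroxy-N-methoxy-N,3,3-trimethylpentanamide | CON(C)C(=O)CC(C)(C)CCO | intermediate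
5 | N-methoxy-N,3,3-trimethyl-5-oxopentanamide | CON(C)C(=O)CC(C)(C)CC=O | intermediate
6 | N-methoxy-N,3,3-trimethylhex-5-enamide | CON(C)C(=O)CC(C)(C)CC=C | intermediate
7 | racemic N-methoxy-N,3,3-trimethyl-4-(oxiran-2-yl)butanamide | CON(C)C(=O)CC(C)(C)CC1CO1 | intermediate
8 | N-methoxy-N,3,3-trimethyl-4-[(2S)-oxiran-2-yl]butanamide | CON(C)C(=O)CC(C)(C)C[C@H]1CO1 | intermediate
9 | 3-bromobut-3-en-1-ol | C=C(Br)CCO | starting material
10 | 3-bromobut-3-en-1-yl trifluoromethanesulfonate | C=C(Br)CCOS(=O)(=O)C(F)(F)F | intermediate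
11 | 1-propynyllithium | CC#C[Li] | starting material
12 | 2-bromohept-1-en-5-yne | C=C(Br)CCC#CC | intermediate
13 | hept-1-en-5-yn-2-yllithium | [Li]C(=C)CCC#CC | intermediate (not isolated)
14 | 2,2-dimethyl-5-methylidene-1-[(2S)-oxiran-2-yl]dec-8-yn-4-one | CC#CCCC(=C)C(=O)CC(C)(C)C[C@H]1CO1 | intermediate
15 | (4S)-2,2-dimethyl-5-methylidene-1-[(2S)-oxiran-2-yl]dec-8-yn-4-ol | CC#CCCC(=C)[C@@H](O)CC(C)(C)C[C@H]1CO1 | intermediate
16 | tert-butyl-[(4S)-2,2-dimethyl-5-methylidene-1-[(2S)-oxiran-2-yl]dec-8-yn-4-yl]oxy-dimethylsilane | CC#CCCC(=C)[C@@H](O[Si](C)(C)C(C)(C)C)CC(C)(C)C[C@H]1CO1 | intermediate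
17 | (5S,9S)-9-(tert-butyldimethylsilyloxy)-7,7-dimethyl-10-methylidenepentadeca-2,13-diyn-5-ol | CC#CCCC(=C)[C@@H](O[Si](C)(C)C(C)(C)C)CC(C)(C)C[C@H](O)CC#CC | intermediate
18 | (5S,9S)-9-(tert-butyldimethylsilyloxy)-7,7-dimethyl-10-methylidene-5-(triethylsilyloxy)pentadeca-2,13-diyne | CC#CCCC(=C)[C@@H](O[Si](C)(C)C(C)(C)C)CC(C)(C)C[C@H](O[Si](CC)(CC)CC)CC#CC | intermediate
19 | (7S,11S)-11-(tert-butyldimethylsilyloxy)-9,9-dimethyl-1-methylidene-7-(triethylsilyloxy)cycloundec-4-yne | C=C1CCC#CC[C@@H](O[Si](CC)(CC)CC)CC(C)(C)C[C@@H]1O[Si](C)(C)C(C)(C)C | intermediate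
20 | (7S,11S)-11-(tert-butyldimethylsilyloxy)-9,9-dimethyl-1-methylidenecycloundec-4-yn-7-ol | C=C1CCC#CC[C@@H](O)CC(C)(C)C[C@@H]1O[Si](C)(C)C(C)(C)C | intermediate (key-step precursor)
21 | (4E,7S,11S)-11-(tert-butyldimethylsilyloxy)-9,9-dimethyl-1-methylidenecycloundec-4-ene-5,7-carbolactone | C=C1CC/C=C2/C(=O)O[C@H](C2)CC(C)(C)C[C@@H]1O[Si](C)(C)C(C)(C)C | intermediate (key-step product)
22 | potassium (4E,7S,11S)-11-(tert-butyldimethylsilyloxy)-7-hydroxy-9,9-dimethyl-1-methylidenecycloundec-4-ene-5-carboxylate | C=C1CC/C=C(/C(=O)[O-])C[C@@H](O)CC(C)(C)C[C@@H]1O[Si](C)(C)C(C)(C)C.[K+] | intermediate (not isolated)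
23 | allyl (4E,7S,11S)-11-(tert-butyldimethylsilyloxy)-7-hydroxy-9,9-dimethyl-1-methylidenecycloundec-4-ene-5-carboxylate | C=C1CC/C=C(/C(=O)OCC=C)C[C@@H](O)CC(C)(C)C[C@@H]1O[Si](C)(C)C(C)(C)C | intermediate
24 | isovaleric anhydride | CC(C)CC(=O)OC(=O)CC(C)C | starting material
25 | allyl (4E,7S,11S)-11-(tert-butyldimethylsilyloxy)-9,9-dimethyl-1-methylidene-7-(3-methylbutanoyloxy)cycloundec-4-ene-5-carboxylate | C=C1CC/C=C(/C(=O)OCC=C)C[C@@H](OC(=O)CC(C)C)CC(C)(C)C[C@@H]1O[Si](C)(C)C(C)(C)C | intermediate
26 | (4E,7S,11S)-11-(tert-butyldimethylsilyloxy)-9,9-dimethyl-1-methylidene-7-(3-methylbutanoyloxy)cycloundec-4-ene-5-carboxylic acid | C=C1CC/C=C(/C(=O)O)C[C@@H](OC(=O)CC(C)C)CC(C)(C)C[C@@H]1O[Si](C)(C)C(C)(C)C | intermediate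
27 | (4E,7S,11S)-11-hydroxy-9,9-dimethyl-1-methylidene-7-(3-methylbutanoyloxy)cycloundec-4-ene-5-carboxylic acid (CNP0400752.1) | C=C1CC/C=C(/C(=O)O)C[C@@H](OC(=O)CC(C)C)CC(C)(C)C[C@@H]1O | target

**Step count and risks**

Total step count: 20. Longest linear sequence: 18 (steps 1–6 and 9–20; steps 7 and 8 make the side fragment).

Steps most likely to fail:

1. Step 14 (ring-closing alkyne metathesis). Ring strain may divert the metathesis equilibrium to the cyclic dimer and open oligomers instead of the monomeric eleven-membered ring. The fallback closes the ring at the C1–C11 bond by a kinetically controlled Nozaki–Hiyama–Kishi reaction; it sets out from 8 and 10 and comes back at 19.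
   - Reduction of the Weinreb amide of 8 with i-Bu2AlH at −78 °C should give 3,3-dimethyl-4-[(2S)-oxiran-2-yl]butanal F1.
   - NaBH4 in MeOH at 0 °C should give 3,3-dimethyl-4-[(2S)-oxiran-2-yl]butan-1-ol F2.
   - TESCl and imidazole should give its triethylsilyl ether F3.
   - Triflate 10 is displaced by lithium (trimethylsilyl)acetylide to (5-bromohex-5-en-1-yn-1-yl)trimethylsilane F4, which K2CO3 in MeOH desilylates to 2-bromohex-1-en-5-yne F5.
   - The lithium acetylide of F5 (n-BuLi, −78 °C) with BF3·OEt2 should open F3 at C6 to (5S)-11-bromo-3,3-dimethyl-1-(triethylsilyloxy)dodec-11-en-7-yn-5-ol F6.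
   - TESCl gives the bis(triethylsilyl) ether F7, and Swern conditions, which oxidise only the primary triethylsilyl ether, should give (5S)-11-bromo-3,3-dimethyl-5-(triethylsilyloxy)dodec-11-en-7-ynal F8.
   - CrCl2 with catalytic NiCl2 in DMSO/THF at high dilution should join C1 to C11 and give 9,9-dimethyl-1-methylidene-7-(triethylsilyloxy)cycloundec-4-yn-11-ol F9 as a mixture at C11.
   - Dess–Martin oxidation gives the cyclic enone F10, reduction with (R)-Me-CBS and catecholborane gives the (11S)-alcohol F11, and TBSCl with imidazole returns 19.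

2. Step 16 (transannular cyclocarbonylation). Insertion of the internal ring alkyne into the palladium–acyl bond may be too slow, so that palladium-mediated cycloisomerisation of the alkynol or acid-induced loss of the allylic silyl ether takes over. The fallback separates hydrometalation from carbonylation; it sets out from 20 and comes back at 21.
   - 1,1,3,3-Tetramethyldisilazane at 60 °C should convert 20 into its dimethylsilyl ether F12.
   - Pt2[(CH2=CHSiMe2)2O]3 should catalyse intramolecular syn hydrosilylation in 5-exo-dig mode to the alkylidene oxasilolane F13, with silicon on C5 and hydrogen on C4 cis to it.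
   - Iododesilylation with retention (N-iodosuccinimide, hexafluoroisopropanol, 0 °C) and aqueous work-up should give the (4E)-5-iodocycloundec-4-en-7-ol F14.
   - Pd(PPh3)4, CO (1 atm) and K2CO3 in MeCN then close the lactone by carbonylative lactonisation of the vinyl iodide with retention of geometry, giving 21.

3. Step 17 (lactone opening and allylation, with step 18). The γ-hydroxy carboxylate or its allyl ester may relactonise before O7 is acylated. The fallback never passes through a γ-hydroxy acid derivative; it sets out from 21, uses 24 and comes back at 26.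
   - i-Bu2AlH at −78 → 0 °C should reduce 21 to the (4E)-5-(hydroxymethyl)cycloundec-4-en-7-ol F15.
   - TESCl and imidazole at −40 °C should silylate only the primary allylic hydroxyl, giving the mono-triethylsilyl ether F16.
   - Anhydride 24 with DMAP acylates O7 to the isovalerate F17.
   - Pyridinium p-toluenesulfonate in MeOH frees the allylic alcohol F18.
   - MnO2 gives the enal F19, and Pinnick oxidation (NaClO2, NaH2PO4, 2-methylbut-2-ene) gives 26.

**Further compounds**

F1 | step 14 | 3,3-dimethyl-4-[(2S)-oxiran-2-yl]butanal | O=CCC(C)(C)C[C@H]1CO1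
F2 | step 14 | 3,3-dimethyl-4-[(2S)-oxiran-2-yl]butan-1-ol | OCCC(C)(C)C[C@H]1CO1
F3 | step 14 | [3,3-dimethyl-4-[(2S)-oxiran-2-yl]butoxy]triethylsilane | CC[Si](CC)(CC)OCCC(C)(C)C[C@H]1CO1
F4 | step 14 | (5-bromohex-5-en-1-yn-1-yl)trimethylsilane | C=C(Br)CCC#C[Si](C)(C)C
F5 | step 14 | 2-bromohex-1-en-5-yne | C=C(Br)CCC#C
F6 | step 14 | (5S)-11-bromo-3,3-dimethyl-1-(triethylsilyloxy)dodec-11-en-7-yn-5-ol | C=C(Br)CCC#CC[C@@H](O)CC(C)(C)CCO[Si](CC)(CC)CC
F7 | step 14 | (5S)-11-bromo-3,3-dimethyl-1,5-bis(triethylsilyloxy)dodec-11-en-7-yne | C=C(Br)CCC#CC[C@@H](O[Si](CC)(CC)CC)CC(C)(C)CCO[Si](CC)(CC)CC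
F8 | step 14 | (5S)-11-bromo-3,3-dimethyl-5-(triethylsilyloxy)dodec-11-en-7-ynal | C=C(Br)CCC#CC[C@@H](O[Si](CC)(CC)CC)CC(C)(C)CC=O
F9 | step 14 | (7S)-9,9-dimethyl-1-methylidene-7-(triethylsilyloxy)cycloundec-4-yn-11-ol (C11 epimers) | C=C1CCC#CC[C@@H](O[Si](CC)(CC)CC)CC(C)(C)CC1O
F10 | step 14 | (7S)-9,9-dimethyl-1-methylidene-7-(triethylsilyloxy)cycloundec-4-yn-11-one | C=C1CCC#CC[C@@H](O[Si](CC)(CC)CC)CC(C)(C)CC1=O
F11 | step 14 | (7S,11S)-9,9-dimethyl-1-methylidene-7-(triethylsilyloxy)cycloundec-4-yn-11-ol | C=C1CCC#CC[C@@H](O[Si](CC)(CC)CC)CC(C)(C)C[C@@H]1O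
F12 | step 16 | (7S,11S)-11-(tert-butyldimethylsilyloxy)-7-(dimethylsilyloxy)-9,9-dimethyl-1-methylidenecycloundec-4-yne | C=C1CCC#CC[C@@H](O[SiH](C)C)CC(C)(C)C[C@@H]1O[Si](C)(C)C(C)(C)C
F13 | step 16 | alkylidene oxasilolane (O7–SiMe2–C5, exocyclic C5=C4, C11 TBS ether) | C=C1CC/C=C2/[Si](C)(C)O[C@H](C2)CC(C)(C)C[C@@H]1O[Si](C)(C)C(C)(C)C
F14 | step 16 | (4E,7S,11S)-11-(tert-butyldimethylsilyloxy)-5-iodo-9,9-dimethyl-1-methylidenecycloundec-4-en-7-ol | C=C1CC/C=C(/I)C[C@@H](O)CC(C)(C)C[C@@H]1O[Si](C)(C)C(C)(C)C
F15 | step 17 | (4E,7S,11S)-11-(tert-butyldimethylsilyloxy)-5-(hydroxymethyl)-9,9-dimethyl-1-methylidenecycloundec-4-en-7-ol | C=C1CC/C=C(/CO)C[C@@H](O)CC(C)(C)C[C@@H]1O[Si](C)(C)C(C)(C)C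
F16 | step 17 | (4E,7S,11S)-11-(tert-butyldimethylsilyloxy)-9,9-dimethyl-1-methylidene-5-(triethylsilyloxymethyl)cycloundec-4-en-7-ol | C=C1CC/C=C(/CO[Si](CC)(CC)CC)C[C@@H](O)CC(C)(C)C[C@@H]1O[Si](C)(C)C(C)(C)C
F17 | step 17 | (4E,7S,11S)-11-(tert-butyldimethylsilyloxy)-9,9-dimethyl-1-methylidene-5-(triethylsilyloxymethyl)cycloundec-4-en-7-yl 3-methylbutanoate | C=C1CC/C=C(/CO[Si](CC)(CC)CC)C[C@@H](OC(=O)CC(C)C)CC(C)(C)C[C@@H]1O[Si](C)(C)C(C)(C)C
F18 | step 17 | (4E,7S,11S)-11-(tert-butyldimethylsilyloxy)-5-(hydroxymethyl)-9,9-dimethyl-1-methylidenecycloundec-4-en-7-yl 3-methylbutanoate | C=C1CC/C=C(/CO)C[C@@H](OC(=O)CC(C)C)CC(C)(C)C[C@@H]1O[Si](C)(C)C(C)(C)C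
F19 | step 17 | (4E,7S,11S)-11-(tert-butyldimethylsilyloxy)-5-formyl-9,9-dimethyl-1-methylidenecycloundec-4-en-7-yl 3-methylbutanoate | C=C1CC/C=C(/C=O)C[C@@H](OC(=O)CC(C)C)CC(C)(C)C[C@@H]1O[Si](C)(C)C(C)(C)C
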